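Ring A of the chromone is a pentasubstituted benzene, and everything rests on building it from a 2-pyrone and an ynol ether. Its contiguous array C4a (acyl), C8a (O), C8 (prenyl), C7 (O), C6 (prenyl), C5 (H) maps onto pyrone 7, ethyl 4-(methoxymethoxy)-3-prenyl-2-oxo-2H-pyran-5-carboxylate, which supplies C4a, C5, C8 and C8a, and silyl ynol ether 13, which supplies C6 and C7. One thermal operation forms C5–C6 and C7–C8, expels CO2 and delivers salicylate 15 with both prenyl groups and two differently protected oxygens in place. Ring C is then grown from the ester carbon, and ring B enters as a phenoxide.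

Key step: step 6

Remark: the target is achiral, so no step sets a lasting stereocentre. Transients 14 and 16 are racemic. The alkene geometry of 3 (isomer mixture) and 23 (drawn Z, as expected for a push-pull enaminone) is lost on ring closure. "Prenyl" means 3-methylbut-2-enyl throughout.

Step 1
Reactants: 1 diethyl 3-oxopentanedioate; 2 triethyl orthoformate
Product: 4 ethyl 4-hydroxy-2-oxo-2H-pyran-5-carboxylate, via ethoxymethylidene diester 3 (not isolated)
Conditions: 2 (1.0 equiv), Ac2O, 130 °C, volatiles distilled off; then 2 M HCl (aq), rt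
Reagents that add atoms: water, O
Why: Knoevenagel-type condensation of one activated methylene with the orthoformate (Ac2O traps the ethanol) should give 3, and acid hydrolysis of its enol ether followed by 6-exo-trig lactonisation of the hydroxymethylidene OH onto the distal ester should give the 4-hydroxy-2-pyrone, one equivalent of 2 keeping the second methylene free.

Step 2
Reactants: 4 ethyl 4-hydroxy-2-oxo-2H-pyran-5-carboxylate; 5 3-methylbut-2-enyl acetate (prenyl acetate)
Product: 6 ethyl 4-hydroxy-3-(3-methylbut-2-enyl)-2-oxo-2H-pyran-5-carboxylate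
Conditions: Pd(PPh3)4 (5 mol %), DBU (1.0 equiv), 5 (1.0 equiv), PhMe, 60 °C
Reagents that add atoms: none
Why: In this Tsuji–Trost allylation the soft pyronate carbon C3 should attack the unhindered CH2 terminus of the (1,1-dimethylallyl)palladium cation, while any O-prenyl ether is re-ionised by zerovalent palladium and so funnels to the C3-prenyl product.

Step 3
Reactants: 6 ethyl 4-hydroxy-3-(3-methylbut-2-enyl)-2-oxo-2H-pyran-5-carboxylate
Product: 7 ethyl 4-(methoxymethoxy)-3-(3-methylbut-2-enyl)-2-oxo-2H-pyran-5-carboxylate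
Conditions: MOMCl, iPr2NEt, CH2Cl2, 0 °C
Reagents that add atoms: chloromethyl methyl ether, COCCl
Why: O-alkylation of the vinylogous acid by the hard, oxocarbenium-like electrophile should occur at O4 because C3 is now fully substituted, and the acetal removes the acidic proton that would destroy the ynol ether in step 6.

Step 4
Reactants: 8 1-bromo-3-methylbut-2-ene (prenyl bromide); 9 ethynylmagnesium bromide
Product: 10 5-methylhex-4-en-1-yne
Conditions: 9 (2 equiv), CuCl (5 mol %), THF, 0 → 40 °C; fractional distillation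
Reagents that add atoms: none
Why: Copper-catalysed coupling of an alkynyl Grignard reagent with a primary allylic bromide should proceed mainly by direct substitution at the CH2 carbon to give the skipped enyne, with the excess of 9 suppressing double alkylation.

Step 5
Reactants: 10 5-methylhex-4-en-1-yne
Product: 13 triisopropyl(5-methylhex-4-en-1-ynyloxy)silane, via lithium acetylide 11 (not isolated), via lithium ynolate 12 (not isolated)
Conditions: n-BuLi, THF, −78 °C; t-BuOOH/LiN(SiMe3)2 (premixed, −78 °C), then 0 °C; TIPSOTf, −78 → 0 °C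
Reagents that add atoms: tert-butyl hydroperoxide, CC(C)(C)OO; triisopropylsilyl trifluoromethanesulfonate, CC(C)[Si](C(C)C)(C(C)C)OS(=O)(=O)C(F)(F)F
Why: Electrophilic oxygen transfer from lithium tert-butyl peroxide to the acetylide (acetylide oxidation) should give ynolate 12, which the bulky silyl triflate traps on oxygen to give the silyl ynol ether, the isolated trisubstituted alkene being inert to the peroxide anion.

Step 6
Reactants: 7 ethyl 4-(methoxymethoxy)-3-(3-methylbut-2-enyl)-2-oxo-2H-pyran-5-carboxylate; 13 triisopropyl(5-methylhex-4-en-1-ynyloxy)silane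
Product: 15 ethyl 2-(methoxymethoxy)-3,5-bis(3-methylbut-2-enyl)-4-(triisopropylsilyloxy)benzoate, via bicyclic lactone 14 (not isolated)
Conditions: 13 (1.5 equiv), PhMe (degassed), 100 °C, sealed tube
Reagents that add atoms: none
Why: The electron-poor pyrone diene (C3=C4–C5=C6) and the electron-rich ynol ether should combine in an asynchronous inverse-electron-demand Diels–Alder reaction, the prenyl-bearing alkyne carbon bonding first to pyrone C6 and the silyloxy-bearing carbon then closing onto C3 to give bridged lactone 14. Lactone 14 then loses CO2 by a retro-[4+2] step, which is irreversible and leaves the benzene ring. The closest known reaction type is the cycloaddition and decarboxylation of 2-pyrone-5-carboxylates with ynamines and alkoxyalkynes to give substituted benzoates. Ring A, the only ring formed, closes by intermolecular [4+2] union of four pyrone carbons with the two alkyne carbons and is aromatised by the CO2 extrusion; no stereocentre survives, 14 being a racemic transient. The selectivity required is regiochemical: C6 is β to the C5 ester and vinylogous to the lactone carbonyl, so it is the most electrophilic diene terminus and pairs with the nucleophilic β-carbon of the ynol ether, which places prenyl at C6 and silyloxy at C7 of the target. Neutral thermal conditions leave the MOM acetal, the silyl ynol ether and both prenyl alkenes untouched.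

Step 7
Reactants: 15 ethyl 2-(methoxymethoxy)-3,5-bis(3-methylbut-2-enyl)-4-(triisopropylsilyloxy)benzoate
Product: 17 2-chloro-1-[2-(methoxymethoxy)-3,5-bis(3-methylbut-2-enyl)-4-(triisopropylsilyloxy)phenyl]ethanone, via lithium hemiketal alkoxide 16 (not isolated)
Conditions: ICH2Cl (2 equiv), MeLi·LiBr (slow addition), THF, −78 °C; aq NH4Cl at −78 °C
Reagents that add atoms: chloroiodomethane, ClCI
Why: Chloromethyllithium formed in situ by iodine–lithium exchange adds to the ester (carbenoid homologation of an ester), and adduct 16, chelated by the ortho MOM oxygen, should persist at −78 °C and collapse to the α-chloroketone only on quench, so a second addition is avoided.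

Step 8
Reactants: 18 2,4-dihydroxybenzaldehyde
Product: 19 2,4-bis(methoxymethoxy)benzaldehyde
Conditions: MOMCl (3 equiv), iPr2NEt (4 equiv), CH2Cl2, 0 °C → reflux
Reagents that add atoms: chloromethyl methyl ether, COCCl
Why: Williamson-type acetalisation of both phenols should go to completion with excess reagent, the hydrogen-bonded 2-OH reacting last.

Step 9
Reactants: 19 2,4-bis(methoxymethoxy)benzaldehyde
Product: 21 2,4-bis(methoxymethoxy)phenol, via aryl formate 20 (not isolated)
Conditions: mCPBA, NaHCO3, CH2Cl2, 0 °C → rt; then K2CO3, MeOH, rt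
Reagents that add atoms: 3-chloroperoxybenzoic acid, OOC(=O)c1cccc(Cl)c1
Why: In this Baeyer–Villiger (Dakin-type) oxidation the electron-rich 2,4-dialkoxyaryl group should migrate in preference to hydrogen, and methanolysis of formate 20 frees the phenol while the buffer protects the acetals.

Step 10
Reactants: 17 2-chloro-1-[2-(methoxymethoxy)-3,5-bis(3-methylbut-2-enyl)-4-(triisopropylsilyloxy)phenyl]ethanone; 21 2,4-bis(methoxymethoxy)phenol
Product: 22 2-[2,4-bis(methoxymethoxy)phenoxy]-1-[2-(methoxymethoxy)-3,5-bis(3-methylbut-2-enyl)-4-(triisopropylsilyloxy)phenyl]ethanone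
Conditions: K2CO3, acetone, 50 °C
Reagents that add atoms: none
Why: Williamson ether synthesis on an α-chloroketone is fast with an electron-rich phenoxide, and the MOM group on the C8a oxygen prevents that oxygen from closing to a benzofuranone.

Step 11
Reactants: 22 2-[2,4-bis(methoxymethoxy)phenoxy]-1-[2-(methoxymethoxy)-3,5-bis(3-methylbut-2-enyl)-4-(triisopropylsilyloxy)phenyl]ethanone
Product: 24 3-(2,4-dihydroxyphenoxy)-6,8-bis(3-methylbut-2-enyl)-7-(triisopropylsilyloxy)-4H-chromen-4-one, via enaminone 23 (not isolated)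
Conditions: DMF-DMA, PhMe, 90 °C; evaporate; then HCl (1.25 M in MeOH, 3 equiv), THF, 40 °C
Reagents that add atoms: N,N-dimethylformamide dimethyl acetal, COC(OC)N(C)C
Why: Condensation of the methylene flanked by ketone and aryloxy with the amide acetal gives enaminone 23, and methanolic acid then removes the three MOM acetals so that the freed C8a phenol closes ring C by 6-endo-trig addition–elimination with loss of dimethylamine (enaminone chromone synthesis), the silyl ether on C7 keeping that oxygen from adding to its flanking prenyl alkenes under acid.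

Step 12
Reactants: 24 3-(2,4-dihydroxyphenoxy)-6,8-bis(3-methylbut-2-enyl)-7-(triisopropylsilyloxy)-4H-chromen-4-one
Product: 25 eryvarin F
Conditions: Bu4NF, AcOH, THF, 0 °C
Reagents that add atoms: none
Why: Fluoride-induced cleavage of the aryl silyl ether should be fast because the 7-oxychromone is a vinylogous carboxylate leaving group, and the acetic acid buffer shields the chromone from base.

Compound list
1 | diethyl 3-oxopentanedioate | CCOC(=O)CC(=O)CC(=O)OCC | starting material
2 | triethyl orthoformate | CCOC(OCC)OCC | starting material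
3 | diethyl 2-(ethoxymethylidene)-3-oxopentanedioate (alkene isomer mixture) | CCOC=C(C(=O)OCC)C(=O)CC(=O)OCC | intermediate
4 | ethyl 4-hydroxy-2-oxo-2H-pyran-5-carboxylate | CCOC(=O)c1coc(=O)cc1O | intermediate
5 | 3-methylbut-2-enyl acetate | CC(=O)OCC=C(C)C | starting material
6 | ethyl 4-hydroxy-3-(3-methylbut-2-enyl)-2-oxo-2H-pyran-5-carboxylate | CCOC(=O)c1coc(=O)c(CC=C(C)C)c1O | intermediate
7 | ethyl 4-(methoxymethoxy)-3-(3-methylbut-2-enyl)-2-oxo-2H-pyran-5-carboxylate | CCOC(=O)c1coc(=O)c(CC=C(C)C)c1OCOC | intermediate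
8 | 1-bromo-3-methylbut-2-ene | CC(C)=CCBr | starting material
9 | ethynylmagnesium bromide | C#C[Mg]Br | starting material
10 | 5-methylhex-4-en-1-yne | CC(C)=CCC#C | intermediate
11 | lithium 5-methylhex-4-en-1-yn-1-ide | [Li]C#CCC=C(C)C | intermediate
12 | lithium 5-methylhex-4-en-1-yn-1-olate | CC(C)=CCC#C[O-].[Li+] | intermediate
13 | triisopropyl(5-methylhex-4-en-1-ynyloxy)silane | CC(C)=CCC#CO[Si](C(C)C)(C(C)C)C(C)C | intermediate
14 | ethyl 8-(methoxymethoxy)-4,6-bis(3-methylbut-2-enyl)-3-oxo-5-(triisopropylsilyloxy)-2-oxabicyclo[2.2.2]octa-5,7-diene-7-carboxylate (racemic) | O=C1OC2C(CC=C(C)C)=C(O[Si](C(C)C)(C(C)C)C(C)C)C1(CC=C(C)C)C(OCOC)=C2C(=O)OCC | intermediate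
15 | ethyl 2-(methoxymethoxy)-3,5-bis(3-methylbut-2-enyl)-4-(triisopropylsilyloxy)benzoate | CCOC(=O)c1cc(CC=C(C)C)c(O[Si](C(C)C)(C(C)C)C(C)C)c(CC=C(C)C)c1OCOC | intermediate
16 | lithium 2-chloro-1-ethoxy-1-[2-(methoxymethoxy)-3,5-bis(3-methylbut-2-enyl)-4-(triisopropylsilyloxy)phenyl]ethanolate (racemic) | CCOC([O-])(CCl)c1cc(CC=C(C)C)c(O[Si](C(C)C)(C(C)C)C(C)C)c(CC=C(C)C)c1OCOC.[Li+] | intermediate
17 | 2-chloro-1-[2-(methoxymethoxy)-3,5-bis(3-methylbut-2-enyl)-4-(triisopropylsilyloxy)phenyl]ethanone | ClCC(=O)c1cc(CC=C(C)C)c(O[Si](C(C)C)(C(C)C)C(C)C)c(CC=C(C)C)c1OCOC | intermediate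
18 | 2,4-dihydroxybenzaldehyde | O=Cc1ccc(O)cc1O | starting material
19 | 2,4-bis(methoxymethoxy)benzaldehyde | COCOc1ccc(C=O)c(OCOC)c1 | intermediate
20 | 2,4-bis(methoxymethoxy)phenyl formate | O=COc1ccc(OCOC)cc1OCOC | intermediate
21 | 2,4-bis(methoxymethoxy)phenol | COCOc1ccc(O)c(OCOC)c1 | intermediate
22 | 2-[2,4-bis(methoxymethoxy)phenoxy]-1-[2-(methoxymethoxy)-3,5-bis(3-methylbut-2-enyl)-4-(triisopropylsilyloxy)phenyl]ethanone | COCOc1ccc(OCC(=O)c2cc(CC=C(C)C)c(O[Si](C(C)C)(C(C)C)C(C)C)c(CC=C(C)C)c2OCOC)c(OCOC)c1 | intermediate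
23 | (Z)-2-[2,4-bis(methoxymethoxy)phenoxy]-3-(dimethylamino)-1-[2-(methoxymethoxy)-3,5-bis(3-methylbut-2-enyl)-4-(triisopropylsilyloxy)phenyl]prop-2-en-1-one | CN(C)/C=C(\Oc1ccc(OCOC)cc1OCOC)C(=O)c1cc(CC=C(C)C)c(O[Si](C(C)C)(C(C)C)C(C)C)c(CC=C(C)C)c1OCOC | intermediate
24 | 3-(2,4-dihydroxyphenoxy)-6,8-bis(3-methylbut-2-enyl)-7-(triisopropylsilyloxy)-4H-chromen-4-one | CC(C)=CCc1cc2c(=O)c(Oc3ccc(O)cc3O)coc2c(CC=C(C)C)c1O[Si](C(C)C)(C(C)C)C(C)C | intermediate
25 | eryvarin F, 3-(2,4-dihydroxyphenoxy)-7-hydroxy-6,8-bis(3-methylbut-2-enyl)-4H-chromen-4-one | CC(C)=CCc1cc2c(=O)c(Oc3ccc(O)cc3O)coc2c(CC=C(C)C)c1O | target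

Total step count: 12 steps.
Longest linear sequence: 8 steps (steps 1, 2, 3, 6, 7, 10, 11, 12).

Steps most likely to fail

Step 6. The C4 alkoxy group damps the electron demand of the diene, so the cycloaddition may be slower than thermal silyl migration in the ynol ether (to a silylketene). The zwitterionic adduct at C6 may also close onto C5 to give a four-membered ring instead of onto C3. The fallback abandons the pyrone and builds the same ring A by arene chemistry, setting out from 18 and returning at 17. Double iodination of 18 (ICl, AcOH) should give 2,4-dihydroxy-3,5-diiodobenzaldehyde F1. Silylation of the non-chelated, more acidic 4-OH (TIPSOTf, 2,6-lutidine, CH2Cl2, −78 °C) gives 2-hydroxy-3,5-diiodo-4-(triisopropylsilyloxy)benzaldehyde F2. MOMCl with iPr2NEt then gives 3,5-diiodo-2-(methoxymethoxy)-4-(triisopropylsilyloxy)benzaldehyde F3. A double Stille coupling with tributyl(3-methylbut-2-enyl)stannane (Pd(PPh3)4, DMF, 90 °C) installs both prenyl groups to give 2-(methoxymethoxy)-3,5-bis(3-methylbut-2-enyl)-4-(triisopropylsilyloxy)benzaldehyde F4. Chloromethyllithium (ICH2Cl, MeLi·LiBr, THF, −78 °C, AcOH quench) adds to the aldehyde to give racemic 2-chloro-1-[2-(methoxymethoxy)-3,5-bis(3-methylbut-2-enyl)-4-(triisopropylsilyloxy)phenyl]ethanol F5, and Dess–Martin oxidation (NaHCO3, CH2Cl2) gives 17.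

Step 2. The O-prenyl ether may fail to funnel to carbon, a second prenyl group may add at C3, attack may occur at the tertiary allyl terminus, or the 4-OH may add across the new alkene. The fallback places the prenyl group before the ring is made, setting out from 1 and returning at 6. Mono-alkylation of the sodium enolate of 1 (NaH, THF, 0 °C, 1 in excess) with 8 should give racemic diethyl 2-(3-methylbut-2-enyl)-3-oxopentanedioate F6. DMF-DMA (PhMe, rt) condenses at the remaining methylene to give diethyl 2-[(dimethylamino)methylidene]-4-(3-methylbut-2-enyl)-3-oxopentanedioate F7. Dilute HCl in THF at rt hydrolyses the enamine and lactonises to 6, under conditions mild enough for the prenyl alkene.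

Step 7. The tetrahedral adduct may collapse before the quench, so that a second carbenoid adds, or the carbenoid may decompose by α-elimination before it reaches the hindered ester. The fallback changes the acyl electrophile to one whose adduct is held by chelation, setting out from 15 and returning at 17. Aminolysis of 15 with MeNH(OMe)·HCl and i-PrMgCl (THF, −20 °C) should give the Weinreb amide N-methoxy-2-(methoxymethoxy)-N-methyl-3,5-bis(3-methylbut-2-enyl)-4-(triisopropylsilyloxy)benzamide F8. Chloromethyllithium (ICH2Cl, MeLi·LiBr, THF, −78 °C) adds once to give the chelated lithium 2-chloro-1-[methoxy(methyl)amino]-1-arylethanolate F9, which releases 17 on aqueous NH4Cl quench.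

Further compounds
F1 | step 6 | 2,4-dihydroxy-3,5-diiodobenzaldehyde | O=Cc1cc(I)c(O)c(I)c1O
F2 | step 6 | 2-hydroxy-3,5-diiodo-4-(triisopropylsilyloxy)benzaldehyde | O=Cc1cc(I)c(O[Si](C(C)C)(C(C)C)C(C)C)c(I)c1O
F3 | step 6 | 3,5-diiodo-2-(methoxymethoxy)-4-(triisopropylsilyloxy)benzaldehyde | COCOc1c(C=O)cc(I)c(O[Si](C(C)C)(C(C)C)C(C)C)c1I
F4 | step 6 | 2-(methoxymethoxy)-3,5-bis(3-methylbut-2-enyl)-4-(triisopropylsilyloxy)benzaldehyde | COCOc1c(C=O)cc(CC=C(C)C)c(O[Si](C(C)C)(C(C)C)C(C)C)c1CC=C(C)C
F5 | step 6 | 2-chloro-1-[2-(methoxymethoxy)-3,5-bis(3-methylbut-2-enyl)-4-(triisopropylsilyloxy)phenyl]ethanol (racemic) | OC(CCl)c1cc(CC=C(C)C)c(O[Si](C(C)C)(C(C)C)C(C)C)c(CC=C(C)C)c1OCOC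
F6 | step 2 | diethyl 2-(3-methylbut-2-enyl)-3-oxopentanedioate (racemic) | CCOC(=O)CC(=O)C(CC=C(C)C)C(=O)OCC
F7 | step 2 | diethyl 2-[(dimethylamino)methylidene]-4-(3-methylbut-2-enyl)-3-oxopentanedioate (racemic, alkene isomer mixture) | CCOC(=O)C(=CN(C)C)C(=O)C(CC=C(C)C)C(=O)OCC
F8 | step 7 | N-methoxy-2-(methoxymethoxy)-N-methyl-3,5-bis(3-methylbut-2-enyl)-4-(triisopropylsilyloxy)benzamide | CON(C)C(=O)c1cc(CC=C(C)C)c(O[Si](C(C)C)(C(C)C)C(C)C)c(CC=C(C)C)c1OCOC
F9 | step 7 | lithium 2-chloro-1-[methoxy(methyl)amino]-1-[2-(methoxymethoxy)-3,5-bis(3-methylbut-2-enyl)-4-(triisopropylsilyloxy)phenyl]ethanolate (racemic) | CON(C)C([O-])(CCl)c1cc(CC=C(C)C)c(O[Si](C(C)C)(C(C)C)C(C)C)c(CC=C(C)C)c1OCOC.[Li+]
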